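**Retrosynthetic overview**
The strategy rests on the only stereocentre, C2 of the dihydropyranone ring (ring C): a benzylic, oxygen-bearing carbon beta to the C4 ketone that carries the 4-geranyloxyphenyl ring (ring B). Cutting the C2–C1' bond leads back to a flat, achiral 7-silyloxychromone and a 4-geranyloxyphenyl boronate.
The chromone (rings A and C) comes from 2,4-dihydroxyacetophenone by 4-O-silylation, enaminone formation and acid ring closure, so the pyranone ring is formed first.
The boronate comes from O-geranylation of 4-hydroxyphenylboronic acid pinacol ester; the 2E alkene is bought with geranyl bromide.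
The two halves are joined at C2 by a rhodium/chiral diene conjugate arylation that closes no ring, and buffered fluoride then frees the 7-OH.

Key step: step 5

Remark on the chemistry: the pinacol ester is assumed to be opened in situ by the aqueous hydroxide of step 5, so no separate unmasking to the boronic acid is planned; the sense of induction ((S,S) diene to 2S) is assigned by analogy with cyclic enones, and the (R,R) ligand would be taken instead if a first run shows the opposite sense.

**Route**

Step 1
Reactants: 1 2,4-dihydroxyacetophenone
Product: 2 1-[2-hydroxy-4-(triisopropylsilyloxy)phenyl]ethan-1-one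
Conditions: TIPSCl (1.05 equiv), imidazole (2.2 equiv), CH2Cl2, 0 °C to rt
Reagents that add atoms: triisopropylsilyl chloride (TIPSCl), CC(C)[Si](Cl)(C(C)C)C(C)C
Why: Selective O-silylation of a phenol: the 2-OH is tied up in a hydrogen bond to the acetyl carbonyl and is hindered, so the bulky silyl chloride should react only at the free, more acidic 4-OH.

Step 2
Reactants: 2 1-[2-hydroxy-4-(triisopropylsilyloxy)phenyl]ethan-1-one
Product: 3 (E)-3-(dimethylamino)-1-[2-hydroxy-4-(triisopropylsilyloxy)phenyl]prop-2-en-1-one
Conditions: Me2NCH(OMe)2 (2.5 equiv), toluene, 90 °C
Reagents that add atoms: N,N-dimethylformamide dimethyl acetal, COC(OC)N(C)C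
Why: Aminomethylenation of the methyl ketone (enaminone condensation) with loss of two methanol gives the E vinylogous amide; the 4-OH that the acetal would methylate is masked as the TIPS ether and the chelated 2-OH is a poor partner for O-methylation.

Step 3
Reactants: 3 (E)-3-(dimethylamino)-1-[2-hydroxy-4-(triisopropylsilyloxy)phenyl]prop-2-en-1-one
Product: 4 7-(triisopropylsilyloxy)-4H-chromen-4-one
Conditions: conc. aq. HCl (2 equiv), CH2Cl2, 25–40 °C; aq. NaHCO3 work-up
Reagents that add atoms: none
Why: Acid-promoted intramolecular oxa-Michael addition of the 2-OH to the protonated vinylogous amide followed by elimination of dimethylamine (the enaminone route to chromones) closes the pyran-4-one ring, and an aryl TIPS ether should tolerate this brief two-phase acid treatment.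

Step 4
Reactants: 5 geranyl bromide [(2E)-1-bromo-3,7-dimethylocta-2,6-diene]; 6 4-hydroxyphenylboronic acid pinacol ester
Product: 7 2-{4-[(2E)-3,7-dimethylocta-2,6-dien-1-yloxy]phenyl}-4,4,5,5-tetramethyl-1,3,2-dioxaborolane
Conditions: K2CO3 (1.5 equiv), dry acetone, 50 °C
Reagents that add atoms: none
Why: Williamson ether synthesis: the phenoxide displaces the primary allylic bromide by SN2 at the unhindered CH2 terminus, so no allylic transposition occurs and the 2E alkene is untouched, and the pinacol boronate is stable to anhydrous carbonate.

Step 5
Reactants: 4 7-(triisopropylsilyloxy)-4H-chromen-4-one; 7 2-{4-[(2E)-3,7-dimethylocta-2,6-dien-1-yloxy]phenyl}-4,4,5,5-tetramethyl-1,3,2-dioxaborolane (2 equiv)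
Product: 8 (2S)-2-{4-[(2E)-3,7-dimethylocta-2,6-dien-1-yloxy]phenyl}-7-(triisopropylsilyloxy)chroman-4-one
Conditions: [RhCl(C2H4)2]2 (2.5 mol%), (S,S)-Ph-bod [(1S,4S)-2,5-diphenylbicyclo[2.2.2]octa-2,5-diene] (5.5 mol%), aq. KOH (0.3 equiv), toluene/H2O (10:1), 40 °C
Reagents that add atoms: none
Why: Hayashi–Miyaura-type cycle: the hydroxo complex of monovalent rhodium generated from [RhCl(C2H4)2]2, the diene and KOH takes over the aryl group of 7 (the pinacol ester being opened to the hydroxyboronate by the aqueous base), the aryl–rhodium species inserts the C2=C3 bond of the bound chromone in a syn 1,4-sense, and water protonates the oxa-π-allyl rhodium enolate, which frees the chromanone and regenerates Rh–OH. The closest known reaction type is the rhodium/chiral diene catalysed asymmetric conjugate addition of arylboronic acids to chromones that delivers flavanones. No ring is closed here: the new C2–C1' bond joins ring B to the preformed benzopyranone (rings A and C), so the chalcone/flavanone oxa-Michael equilibrium is never called upon. The single new stereocentre C2 is controlled by the C2-symmetric diene, whose phenyl groups shield one enantioface of the coordinated planar enone during the insertion; the (S,S) antipode is expected to give 2S. The step needs enantioface selectivity, 1,4- rather than 1,2-addition and a single arylation, which the π-accepting diene on rhodium and the vinylogous-ester character of the chromone provide, and it needs the product to keep its configuration, which the 7-O-TIPS group (no phenoxide that would deaden the enone or promote opening), the sub-stoichiometric hydroxide and the two-phase medium are meant to secure. The trisubstituted alkenes and the allylic aryl ether of the geranyl chain bind rhodium poorly and should pass unchanged.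

Step 6
Reactants: 8 (2S)-2-{4-[(2E)-3,7-dimethylocta-2,6-dien-1-yloxy]phenyl}-7-(triisopropylsilyloxy)chroman-4-one
Product: 9 (2S)-7-hydroxy-2-{4-[(2E)-3,7-dimethylocta-2,6-dien-1-yloxy]phenyl}chroman-4-one (target CNP0302343.1)
Conditions: Bu4NF (1.2 equiv), AcOH (1.5 equiv), THF, 0 °C; pH 7 buffer quench
Reagents that add atoms: none
Why: Buffered fluoride desilylation: fluoride attacks silicon of the aryl silyl ether (made labile by the para ketone) while acetic acid protonates the phenoxide as it forms, so that enolisation at C3 and retro-oxa-Michael opening, the channels that would scramble C2, should stay closed.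

**Compound list**
1 | 2,4-dihydroxyacetophenone | CC(=O)c1ccc(O)cc1O | starting material
2 | 1-[2-hydroxy-4-(triisopropylsilyloxy)phenyl]ethan-1-one | CC(=O)c1ccc(O[Si](C(C)C)(C(C)C)C(C)C)cc1O | intermediate
3 | (E)-3-(dimethylamino)-1-[2-hydroxy-4-(triisopropylsilyloxy)phenyl]prop-2-en-1-one | CN(C)/C=C/C(=O)c1ccc(O[Si](C(C)C)(C(C)C)C(C)C)cc1O | intermediate
4 | 7-(triisopropylsilyloxy)-4H-chromen-4-one | O=c1ccoc2cc(O[Si](C(C)C)(C(C)C)C(C)C)ccc12 | intermediate
5 | geranyl bromide, (2E)-1-bromo-3,7-dimethylocta-2,6-diene | CC(C)=CCC/C(C)=C/CBr | starting material
6 | 4-hydroxyphenylboronic acid pinacol ester | CC1(C)OB(c2ccc(O)cc2)OC1(C)C | starting material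
7 | 2-{4-[(2E)-3,7-dimethylocta-2,6-dien-1-yloxy]phenyl}-4,4,5,5-tetramethyl-1,3,2-dioxaborolane | CC(C)=CCC/C(C)=C/COc1ccc(B2OC(C)(C)C(C)(C)O2)cc1 | intermediate
8 | (2S)-2-{4-[(2E)-3,7-dimethylocta-2,6-dien-1-yloxy]phenyl}-7-(triisopropylsilyloxy)chroman-4-one | CC(C)=CCC/C(C)=C/COc1ccc([C@@H]2CC(=O)c3ccc(O[Si](C(C)C)(C(C)C)C(C)C)cc3O2)cc1 | intermediate
9 | (2S)-7-hydroxy-2-{4-[(2E)-3,7-dimethylocta-2,6-dien-1-yloxy]phenyl}chroman-4-one | CC(C)=CCC/C(C)=C/COc1ccc([C@@H]2CC(=O)c3ccc(O)cc3O2)cc1 | target

**Step count**
Total steps: 6. Longest linear sequence: 5 steps (steps 1, 2, 3, 5, 6); the boronate branch adds step 4.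

**Steps most likely to fail**

Step 5. The aryl transfer from the pinacol ester to rhodium may be slow enough that protodeboronation outruns addition. The enantioface discrimination may be insufficient. The base may trigger retro-oxa-Michael opening of the product and erode its enantiomeric purity. The fallback sets out from 7: the pinacol ester is cleaved oxidatively (NaIO4, NH4OAc, acetone/H2O, rt) to 4-[(2E)-3,7-dimethylocta-2,6-dien-1-yloxy]phenylboronic acid F1. F1 is then joined to chromone 4 with the other established catalyst class for chromone arylation, a cationic divalent-palladium/pyridine–oxazoline system (Pd(OCOCF3)2, the t-Bu-PyOx antipode that gives 2S, NH4PF6, H2O, 1,2-dichloroethane, 40–60 °C, under air). That cycle (transmetalation to cationic palladium, enantioselective insertion, protonolysis of the palladium enolate) needs no base and uses a different stereocontrolling ligand. It comes back to the route at 8.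

Step 6. Fluoride or phenoxide basicity may cause enolisation at C3 and opening to the 2'-hydroxychalcone, whose re-closure is unselective, so enantiopurity is lost. Cleavage of the hindered silyl ether may also be incomplete under the buffered conditions. The fallback removes the silyl group before the stereocentre exists. From 4, Bu4NF in THF gives 7-hydroxy-4H-chromen-4-one F2, which is achiral and has nothing to scramble. F2 is arylated with 7 using the preformed hydroxo dimer [Rh(OH)((S,S)-Ph-bod)]2 in dioxane/H2O without added base, so that the phenol stays un-ionised and the chromone stays electrophilic. Protonation of the rhodium enolate then gives 9 directly, and no deprotection follows the stereodefining step.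

Step 2. The acetal may O-methylate the phenol, or the methoxide and dimethylamine set free at 90 °C may strip the aryl silyl ether, giving mixtures. The fallback sets out from 2: a Claisen-type C-formylation at low temperature (NaH, ethyl formate, THF, 0 °C to rt, then dilute aqueous acid) should give the cyclic hemiacetal 2-hydroxy-7-(triisopropylsilyloxy)chroman-4-one F3, racemic at a centre that the next operation destroys. Acid-catalysed dehydration (cat. p-TsOH, toluene, 60 °C) then gives chromone 4, where the route is rejoined; enaminone 3 and step 3 are bypassed.

**Further compounds**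
F1 | step 5 | 4-[(2E)-3,7-dimethylocta-2,6-dien-1-yloxy]phenylboronic acid | CC(C)=CCC/C(C)=C/COc1ccc(B(O)O)cc1
F2 | step 6 | 7-hydroxy-4H-chromen-4-one | O=c1ccoc2cc(O)ccc12
F3 | step 2 | 2-hydroxy-7-(triisopropylsilyloxy)chroman-4-one (racemic) | OC1CC(=O)c2ccc(O[Si](C(C)C)(C(C)C)C(C)C)cc2O1
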